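**Plan**

- Retrosynthesis: the methylene bridge between arene C6 and pyranone C3 is cut first (both C–C bonds, a Mannich-type union through one carbon), then the arene bond C6–C7, then the C8–acyl and C4a–acetyl bonds, then C8a–C8, and last the ring C–O bond of a δ-lactone that goes back to a cyclopentanone.
- Enabling feature: the acylphloroglucinol ring is a branched tetraketide whose C8a oxygen is already O1 of the dihydropyran ring. C8a is therefore locked as an enol ether, and only a methyl ketone (C5 with its methyl C6, on C4a) and an ester (C7, on C8) remain to be folded; joining C6 to C7 can give only the 8-acyl chroman.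
- Forward: the dihydropyran ring comes first (Baeyer–Villiger lactone, then ester-enolate addition and dehydration). Its two dienolate termini C4a and C8 are acylated in turn, the benzene ring is closed by intramolecular Claisen condensation, and the separately made pyranone ring is attached in the last step.
- Stereochemistry: C3 comes from CBS desymmetrisation of a prochiral 1,3-dione and is carried through untouched. The sec-butyl centre is bought as (S)-2-methylbutanoic acid and always sits beside an enolised or chelated ketone.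

Key step: step 8

Remark: in the CBS reduction of 1 the quaternary carbon is taken as the large carbonyl substituent, so the (R)-catalyst is expected to give the (S)-alcohol; if the sense proves opposite, the (S)-catalyst is used. Compounds 7 and 10 are written as single tautomers; 6 and 15 are used as E/Z mixtures.

**Route**

Step 1
Reactants: 1 2,2-dimethylcyclopentane-1,3-dione
Product: 2 (3S)-3-hydroxy-2,2-dimethylcyclopentan-1-one
Conditions: (R)-Me-CBS oxazaborolidine [(R)-1-methyl-3,3-diphenyltetrahydro-1H,3H-pyrrolo[1,2-c][1,3,2]oxazaborole] (10 mol %), BH3·SMe2 (0.6 equiv), THF, −20 °C; MeOH, then aqueous work-up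
Reagents that add atoms: none
Why: Corey–Bakshi–Shibata reduction desymmetrises the prochiral, non-enolisable 1,3-dione, the catalyst-bound borane delivering hydride to one carbonyl face with the quaternary carbon as the large group so that the new carbinol centre should be S, while sub-stoichiometric borane limits over-reduction to the diol.

Step 2
Reactants: 2 (3S)-3-hydroxy-2,2-dimethylcyclopentan-1-one
Product: 3 (3S)-3-(tert-butyldimethylsilyloxy)-2,2-dimethylcyclopentan-1-one
Conditions: t-BuMe2SiCl, imidazole, DMF, rt
Reagents that add atoms: tert-butyldimethylsilyl chloride, CC(C)(C)[Si](C)(C)Cl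
Why: Imidazole-promoted silylation of a secondary alcohol should be clean, and the β-silyloxy ketone cannot eliminate because the carbon between the two functions is quaternary.

Step 3
Reactants: 3 (3S)-3-(tert-butyldimethylsilyloxy)-2,2-dimethylcyclopentan-1-one
Product: 4 (5S)-5-(tert-butyldimethylsilyloxy)-6,6-dimethyloxan-2-one
Conditions: mCPBA (1.5 equiv), CH2Cl2, 0 °C → rt
Reagents that add atoms: 3-chloroperoxybenzoic acid, OOC(=O)c1cccc(Cl)c1
Why: Baeyer–Villiger oxidation in which the quaternary carbon migrates in preference to the methylene, placing oxygen between the carbonyl and CMe2 with the silyloxy centre untouched, so that the O1–C2 and O1–C8a bonds of the future chroman are fixed without any 5-exo/6-endo ambiguity.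

Step 4
Reactants: 4 (5S)-5-(tert-butyldimethylsilyloxy)-6,6-dimethyloxan-2-one
Product: 6 methyl 2-[(5S)-5-(tert-butyldimethylsilyloxy)-6,6-dimethyloxan-2-ylidene]acetate, via hemiketal 5 (not isolated)
Conditions: MeOAc, LiN(iPr)2 (2.5 equiv), THF, −78 °C; AcOH; then crude 5, MsCl, Et3N, CH2Cl2, 0 °C → rt
Reagents that add atoms: methyl acetate, COC(C)=O
Why: Claisen-type addition of the lithium enolate of methyl acetate to the δ-lactone stops at the hemiketal (ring tautomer of the β-keto ester), and mesylation of the anomeric hydroxyl with loss of the acidic C8 proton gives the ester-conjugated exocyclic enol ether (dehydration to a vinylogous carbonate).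

Step 5
Reactants: 6 methyl 2-[(5S)-5-(tert-butyldimethylsilyloxy)-6,6-dimethyloxan-2-ylidene]acetate
Product: 7 methyl 2-[(5S)-3-acetyl-5-(tert-butyldimethylsilyloxy)-6,6-dimethyl-5,6-dihydro-4H-pyran-2-yl]acetate
Conditions: LiN(iPr)2 (1.2 equiv), THF, −78 °C; MeC(O)N(OMe)Me, −78 → −20 °C; AcOH
Reagents that add atoms: N-methoxy-N-methylacetamide, CC(=O)N(C)OC
Why: γ-Deprotonation of the β-alkoxy acrylate gives a dienolate that behaves as an O-alkylated acetoacetate dianion and is acylated at its terminal carbon C4a (γ-acylation, as known for 3-alkoxycrotonate anions) by the Weinreb amide, whose chelated adduct releases the ketone only on quench, after which the product should settle as the ketone-conjugated endocyclic enol ether.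

Step 6
Reactants: 8 (2S)-2-methylbutanoic acid
Product: 9 (2S)-2-methylbutanoyl chloride
Conditions: (COCl)2, DMF (cat.), CH2Cl2, 0 °C → rt
Reagents that add atoms: oxalyl chloride, O=C(Cl)C(=O)Cl
Why: Acid chloride formation through the Vilsmeier-type chloroiminium intermediate runs without added base, so no ketene can form and the α-stereocentre should be retained.

Step 7
Reactants: 7 methyl 2-[(5S)-3-acetyl-5-(tert-butyldimethylsilyloxy)-6,6-dimethyl-5,6-dihydro-4H-pyran-2-yl]acetate; 9 (2S)-2-methylbutanoyl chloride
Product: 10 methyl (4S)-2-[(5S)-3-acetyl-5-(tert-butyldimethylsilyloxy)-6,6-dimethyl-5,6-dihydro-4H-pyran-2-yl]-4-methyl-3-oxohexanoate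
Conditions: NaH (2.2 equiv), THF, 0 °C; 9 (1.1 equiv), 0 °C → rt; AcOH
Reagents that add atoms: none
Why: C-acylation of a stabilised sodium enolate by an acid chloride, the enolate being formed at C8 (α to the ester and vinylogous to the acetyl group) and reacting at that unhindered terminus, while the second equivalent of base removes the more acidic proton of the tricarbonyl product and thereby also shields the adjacent sec-butyl stereocentre.

Step 8
Reactants: 10 methyl (4S)-2-[(5S)-3-acetyl-5-(tert-butyldimethylsilyloxy)-6,6-dimethyl-5,6-dihydro-4H-pyran-2-yl]-4-methyl-3-oxohexanoate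
Product: 12 (2S)-1-[(3S)-3-(tert-butyldimethylsilyloxy)-5,7-dihydroxy-2,2-dimethyl-3,4-dihydro-2H-chromen-8-yl]-2-methylbutan-1-one, via enol-ether dione 11 (not isolated)
Conditions: LiN(iPr)2 (3.2 equiv), THF, −78 °C → rt; 1 M HCl
Reagents that add atoms: none
Why: The first equivalent of LiN(iPr)2 removes the C8 proton and gives a lithium-chelated enolate whose charge rests mainly on the sec-butyl ketone oxygen, which shuts that ketone down as an aldol acceptor and shields the neighbouring stereocentre, and the next equivalent deprotonates the acetyl methyl group, the kinetic α′ site of a β-alkoxy enone, to give the C6 enolate. C6 then attacks the ester carbon C7 held cis to it across the C4a=C8a bond, closing the carbocycle in a 6-exo-trig mode; methoxide leaves, and the enol-ether dione 11 is deprotonated and tautomerises to the 5,7-dihydroxy arene on acidification. The closest known reactions are the Dieckmann-type Claisen cyclisation of δ-keto esters to cyclohexane-1,3-diones and the base-induced Claisen folding of polyketo esters to acylphloroglucinols. No stereocentre is created; C3 is remote and the sec-butyl centre stays next to an enolate throughout. The step needs C-acylation at the ester to win over aldol closure onto the ketone and over O-acylation by the acetyl oxygen to a pyranone; the first is secured by prior enolisation and α-branching of the ketone, the second by turning the acetyl group into its carbon-nucleophilic enolate at low temperature before the mixture is warmed. Because the C8a oxygen is already the ring ether O1, the only arene that can result is the 8-acyl chroman with O1 next to the acyl group.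

Step 9
Reactants: 12 (2S)-1-[(3S)-3-(tert-butyldimethylsilyloxy)-5,7-dihydroxy-2,2-dimethyl-3,4-dihydro-2H-chromen-8-yl]-2-methylbutan-1-one
Product: 13 (2S)-1-[(3S)-3,5,7-trihydroxy-2,2-dimethyl-3,4-dihydro-2H-chromen-8-yl]-2-methylbutan-1-one
Conditions: HF·pyridine, THF, 0 °C → rt
Reagents that add atoms: none
Why: Fluoride-driven desilylation of the secondary silyl ether under mildly acidic conditions, to which the phenols, the aryl ketone and its α-stereocentre are inert.

Step 10
Reactants: 14 pentan-3-one
Product: 15 3-(trimethylsilyloxy)pent-2-ene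
Conditions: Me3SiCl, Et3N, DMF, 80 °C
Reagents that add atoms: chlorotrimethylsilane, C[Si](C)(C)Cl
Why: Silyl enol ether formation under equilibrating amine conditions, which for the symmetrical ketone can give only one regioisomer.

Step 11
Reactants: 15 3-(trimethylsilyloxy)pent-2-ene
Product: 17 6-ethyl-4-hydroxy-5-methyl-2H-pyran-2-one, via acid chloride 16 (not isolated)
Conditions: ClC(O)CH2C(O)Cl, Et2O, −78 °C → rt
Reagents that add atoms: malonyl dichloride, O=C(Cl)CC(=O)Cl
Why: C-acylation of the silyl enol ether by malonyl dichloride gives the 3,5-dioxo acid chloride, whose ketone enol oxygen then closes onto the remaining acyl chloride (acylation–lactonisation route to 4-hydroxy-2-pyranones).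

Step 12
Reactants: 13 (2S)-1-[(3S)-3,5,7-trihydroxy-2,2-dimethyl-3,4-dihydro-2H-chromen-8-yl]-2-methylbutan-1-one; 17 6-ethyl-4-hydroxy-5-methyl-2H-pyran-2-one
Product: 19 6-ethyl-4-hydroxy-5-methyl-3-({(3S)-3,5,7-trihydroxy-2,2-dimethyl-8-[(2S)-2-methylbutanoyl]-3,4-dihydro-2H-chromen-6-yl}methyl)-2H-pyran-2-one, via Mannich base 18 (not isolated)
Conditions: Me2N=CH2 I (1.05 equiv), MeCN, 0 °C → rt; then 17 (2 equiv), 80 °C
Reagents that add atoms: dimethylmethylideneammonium iodide (Eschenmoser's salt), C=[N+](C)C.[I-]
Why: Mannich aminomethylation at C6, the only free and most electron-rich arene carbon, followed by thermal loss of dimethylamine to an ortho-quinone methide that is trapped at C3 of the acidic pyranone (Mannich/elimination–Michael coupling, the usual way to methylene-bridged phloroglucinol–pyranone dimers), with no homodimer possible on the arene side.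

**Compound list**

1 | 2,2-dimethylcyclopentane-1,3-dione | CC1(C)C(=O)CCC1=O | starting material
2 | (3S)-3-hydroxy-2,2-dimethylcyclopentan-1-one | CC1(C)[C@@H](O)CCC1=O | intermediate
3 | (3S)-3-(tert-butyldimethylsilyloxy)-2,2-dimethylcyclopentan-1-one | CC1(C)[C@@H](O[Si](C)(C)C(C)(C)C)CCC1=O | intermediate
4 | (5S)-5-(tert-butyldimethylsilyloxy)-6,6-dimethyloxan-2-one | O=C1CC[C@H](O[Si](C)(C)C(C)(C)C)C(C)(C)O1 | intermediate
5 | methyl 2-[(5S)-5-(tert-butyldimethylsilyloxy)-2-hydroxy-6,6-dimethyloxan-2-yl]acetate (hemiketal, not isolated) | COC(=O)CC1(O)CC[C@H](O[Si](C)(C)C(C)(C)C)C(C)(C)O1 | intermediate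
6 | methyl 2-[(5S)-5-(tert-butyldimethylsilyloxy)-6,6-dimethyloxan-2-ylidene]acetate (E/Z mixture) | COC(=O)C=C1CC[C@H](O[Si](C)(C)C(C)(C)C)C(C)(C)O1 | intermediate
7 | methyl 2-[(5S)-3-acetyl-5-(tert-butyldimethylsilyloxy)-6,6-dimethyl-5,6-dihydro-4H-pyran-2-yl]acetate | COC(=O)CC1=C(C(C)=O)C[C@H](O[Si](C)(C)C(C)(C)C)C(C)(C)O1 | intermediate
8 | (2S)-2-methylbutanoic acid | CC[C@H](C)C(=O)O | starting material
9 | (2S)-2-methylbutanoyl chloride | CC[C@H](C)C(Cl)=O | intermediate
10 | methyl (4S)-2-[(5S)-3-acetyl-5-(tert-butyldimethylsilyloxy)-6,6-dimethyl-5,6-dihydro-4H-pyran-2-yl]-4-methyl-3-oxohexanoate (C2 epimers/enol) | COC(=O)C(C(=O)[C@@H](C)CC)C1=C(C(C)=O)C[C@H](O[Si](C)(C)C(C)(C)C)C(C)(C)O1 | intermediate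
11 | (3S)-3-(tert-butyldimethylsilyloxy)-2,2-dimethyl-8-[(2S)-2-methylbutanoyl]-3,4-dihydro-2H-chromene-5,7(6H,8H)-dione (not isolated) | O=C1CC(=O)C(C(=O)[C@@H](C)CC)C2=C1C[C@H](O[Si](C)(C)C(C)(C)C)C(C)(C)O2 | intermediate
12 | (2S)-1-[(3S)-3-(tert-butyldimethylsilyloxy)-5,7-dihydroxy-2,2-dimethyl-3,4-dihydro-2H-chromen-8-yl]-2-methylbutan-1-one | Oc1cc(O)c(C(=O)[C@@H](C)CC)c2OC(C)(C)[C@@H](O[Si](C)(C)C(C)(C)C)Cc12 | intermediate
13 | (2S)-1-[(3S)-3,5,7-trihydroxy-2,2-dimethyl-3,4-dihydro-2H-chromen-8-yl]-2-methylbutan-1-one | Oc1cc(O)c(C(=O)[C@@H](C)CC)c2OC(C)(C)[C@@H](O)Cc12 | intermediate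
14 | pentan-3-one | CCC(=O)CC | starting material
15 | 3-(trimethylsilyloxy)pent-2-ene (E/Z mixture) | CC=C(CC)O[Si](C)(C)C | intermediate
16 | 4-methyl-3,5-dioxoheptanoyl chloride (not isolated) | CCC(=O)C(C)C(=O)CC(Cl)=O | intermediate
17 | 6-ethyl-4-hydroxy-5-methyl-2H-pyran-2-one | CCc1oc(=O)cc(O)c1C | intermediate
18 | (2S)-1-[(3S)-6-[(dimethylamino)methyl]-3,5,7-trihydroxy-2,2-dimethyl-3,4-dihydro-2H-chromen-8-yl]-2-methylbutan-1-one (not isolated) | CN(C)Cc1c(O)c2c(c(C(=O)[C@@H](C)CC)c1O)OC(C)(C)[C@@H](O)C2 | intermediate
19 | 6-ethyl-4-hydroxy-5-methyl-3-({(3S)-3,5,7-trihydroxy-2,2-dimethyl-8-[(2S)-2-methylbutanoyl]-3,4-dihydro-2H-chromen-6-yl}methyl)-2H-pyran-2-one | CCc1oc(=O)c(Cc2c(O)c3c(c(C(=O)[C@@H](C)CC)c2O)OC(C)(C)[C@@H](O)C3)c(O)c1C | target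

**Step count and risks**

Total: 12 steps. Longest linear sequence: 9 steps (steps 1, 2, 3, 4, 5, 7, 8, 9, 12).

Step 8 (ring closure). The dianion may stay inert because the enolised β-keto ester drains electrophilicity from the ester carbonyl. Closure may also take the aldol course onto the sec-butyl ketone, or the acetyl oxygen may acylate to give a fused pyranone. Fallback, setting out from 7 and returning at 12: the same C6–C7 bond is closed before the acyl group is present. Compound 7, which has no competing ketone and a far less acidic C8, is heated with NaOMe in MeOH (Claisen cyclisation and aromatisation) to give (3S)-3-(tert-butyldimethylsilyloxy)-2,2-dimethyl-3,4-dihydro-2H-chromene-5,7-diol F1. Friedel–Crafts acylation of F1 with 9 (TiCl4, CH2Cl2, 0 °C) should then give 12 together with its 6-acyl isomer, which has to be separated; the price is the loss of built-in regiocontrol.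

Step 7 (C8 acylation). Acylation may occur at the acetyl oxygen instead of C8, a second acylation may follow at the acetyl methyl group, or the sodium enolate of 7 may lactonise to a pyranone with loss of methoxide before it is acylated. Fallback, setting out from 4 and returning at 10: the acyl group is introduced while C8 is the methylene of a true β-keto ester. Lactone 4 is acetylated at its α-carbon (LiN(iPr)2, then MeC(O)N(OMe)Me) to (5S)-3-acetyl-5-(tert-butyldimethylsilyloxy)-6,6-dimethyloxan-2-one F2. The ketone is masked with 1,2-bis(trimethylsilyloxy)ethane and catalytic Me3SiOTf as (5S)-5-(tert-butyldimethylsilyloxy)-6,6-dimethyl-3-(2-methyl-1,3-dioxolan-2-yl)oxan-2-one F3. Lithiated methyl acetate adds to give methyl 2-[(5S)-5-(tert-butyldimethylsilyloxy)-2-hydroxy-6,6-dimethyl-3-(2-methyl-1,3-dioxolan-2-yl)oxan-2-yl]acetate F4. F4 is C-acylated with 9 under MgCl2/pyridine soft-enolisation conditions to methyl (4S)-2-[(5S)-5-(tert-butyldimethylsilyloxy)-2-hydroxy-6,6-dimethyl-3-(2-methyl-1,3-dioxolan-2-yl)oxan-2-yl]-4-methyl-3-oxohexanoate F5. Pyridinium tosylate in wet acetone then removes the ketal and dehydrates the hemiketal towards the acetyl group to give 10.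

Step 5 (C4a acetylation). The dienolate may be attacked at its α-carbon instead of the γ-terminus, may be quenched by proton transfer from the Weinreb amide, or the product enolate may lactonise. Fallback, setting out from 6 and returning at 7: the acylation is run on a neutral silyl dienol ether instead of the lithium dienolate. Compound 6 is converted with LiN(iPr)2 and Me3SiCl into (5S)-5-(tert-butyldimethylsilyloxy)-2-[2-methoxy-2-(trimethylsilyloxy)ethenyl]-6,6-dimethyl-5,6-dihydro-4H-pyran F6. This 1-alkoxy-1-silyloxy diene is acylated at its terminal carbon with acetyl chloride (CH2Cl2, −78 °C, ZnCl2 catalysis if needed; vinylogous Mukaiyama-type acylation) to give 7.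

Further compounds
F1 | step 8 | (3S)-3-(tert-butyldimethylsilyloxy)-2,2-dimethyl-3,4-dihydro-2H-chromene-5,7-diol | Oc1cc(O)c2C[C@H](O[Si](C)(C)C(C)(C)C)C(C)(C)Oc2c1
F2 | step 7 | (5S)-3-acetyl-5-(tert-butyldimethylsilyloxy)-6,6-dimethyloxan-2-one | CC(=O)C1C[C@H](O[Si](C)(C)C(C)(C)C)C(C)(C)OC1=O
F3 | step 7 | (5S)-5-(tert-butyldimethylsilyloxy)-6,6-dimethyl-3-(2-methyl-1,3-dioxolan-2-yl)oxan-2-one | CC1(OCCO1)C2C[C@H](O[Si](C)(C)C(C)(C)C)C(C)(C)OC2=O
F4 | step 7 | methyl 2-[(5S)-5-(tert-butyldimethylsilyloxy)-2-hydroxy-6,6-dimethyl-3-(2-methyl-1,3-dioxolan-2-yl)oxan-2-yl]acetate | COC(=O)CC1(O)OC(C)(C)[C@@H](O[Si](C)(C)C(C)(C)C)CC1C2(C)OCCO2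
F5 | step 7 | methyl (4S)-2-[(5S)-5-(tert-butyldimethylsilyloxy)-2-hydroxy-6,6-dimethyl-3-(2-methyl-1,3-dioxolan-2-yl)oxan-2-yl]-4-methyl-3-oxohexanoate | COC(=O)C(C(=O)[C@@H](C)CC)C1(O)OC(C)(C)[C@@H](O[Si](C)(C)C(C)(C)C)CC1C2(C)OCCO2
F6 | step 5 | (5S)-5-(tert-butyldimethylsilyloxy)-2-[2-methoxy-2-(trimethylsilyloxy)ethenyl]-6,6-dimethyl-5,6-dihydro-4H-pyran | COC(O[Si](C)(C)C)=CC1=CC[C@H](O[Si](C)(C)C(C)(C)C)C(C)(C)O1
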